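**Strategy.** The target is read as a Diels–Alder pseudo-dimer of two dehydrozaluzanin-type guaianolides, and everything rests on making that monomer by a (3+2) annulation. The cyclopentanone ring of the spiro unit (C1–C5, guaiane numbering) is disconnected at C4–C5 and C2–C1. A γ-chloro-β-keto ester supplies C2–C3(=O)–C4 and adds across the C1=C5 enone of a limonene-derived cycloheptenone (C10 ketone, O-6 and the C7 side chain in place) by tandem Michael addition/enolate alkylation. This sets C5 and C1 and leaves C10=O and the C4 ester as handles for both exocyclic methylenes. The same annulation run through an O-6 tether gives the 5-epi monomer; its trienone and the natural monomer unite in a late endo Diels–Alder reaction that creates spiro C4.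

Key step: step 8

Remark: guaiane numbering is used throughout (C1–C15 for the spiro-cyclopentanone unit, primed numbers for the cyclopentenone unit; α is the face of H-7). The SMILES places H-5' cis to H-6', so the diene half is built deliberately as the 5-epi series (steps 13–19) and not by equilibration.

Step 1
Reactants: 1 (+)-limonene 1,2-oxide ((4R); cis/trans mixture at the epoxide)
Product: 2 (3R)-6-oxo-3-(prop-1-en-2-yl)heptanal
Conditions: H5IO6, THF/H2O, 0 °C to rt
Reagents that add atoms: water, O
Why: Epoxide hydrolysis and periodate glycol cleavage (Malaprade reaction) should open the ring between C10 and C5 while the isopropenyl group and the C7 stereocentre, which comes from limonene, stay untouched.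

Step 2
Reactants: 2 (3R)-6-oxo-3-(prop-1-en-2-yl)heptanal
Product: 3 (2S,3S)-1,6-dioxo-3-(prop-1-en-2-yl)heptan-2-yl benzoate
Conditions: (PhCO2)2, (S)-2-(triphenylmethyl)pyrrolidine (10 mol %), hydroquinone (10 mol %), THF, 0 °C
Reagents that add atoms: dibenzoyl peroxide, O=C(OOC(=O)c1ccccc1)c1ccccc1
Why: Enamine-catalysed α-benzoyloxylation of the aldehyde (the methyl ketone forms its enamine far more slowly) should place O-6 on the α face, the trityl group shielding one enamine face so that the catalyst and not C7 sets C6 (the antipodal catalyst is taken if the sense proves opposite).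

Step 3
Reactants: 3 (2S,3S)-1,6-dioxo-3-(prop-1-en-2-yl)heptan-2-yl benzoate
Product: 4 (3R,4S)-7-oxo-4-(prop-1-en-2-yl)oct-1-en-3-yl benzoate
Conditions: CH2I2, Zn, Ti(OiPr)4, THF, 0 °C to rt
Reagents that add atoms: diiodomethane, ICI
Why: Takai-type methylenation with the gem-dizinc reagent is non-basic and aldehyde-selective, so the epimerisable α-benzoyloxy centre, the benzoate and the methyl ketone should survive.

Step 4
Reactants: 4 (3R,4S)-7-oxo-4-(prop-1-en-2-yl)oct-1-en-3-yl benzoate
Product: 7 (3R,4S)-7-oxo-4-(prop-1-en-2-yl)nona-1,8-dien-3-yl benzoate, via Mannich base 5 (not isolated), via ammonium iodide 6 (not isolated)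
Conditions: LiN(iPr)2, THF, −78 °C; CH2=NMe2+ I−; then MeI, CH2Cl2, rt; then NaHCO3 (aq)
Reagents that add atoms: N,N-dimethylmethyleneiminium iodide (Eschenmoser's salt), C=[N+](C)C.[I-]
Why: Kinetic deprotonation at the methyl group, Mannich reaction, N-methylation and E1cB elimination should turn the methyl ketone into the vinyl ketone needed for ring closure.

Step 5
Reactants: 7 (3R,4S)-7-oxo-4-(prop-1-en-2-yl)nona-1,8-dien-3-yl benzoate
Product: 8 (1R,7S)-4-oxo-7-(prop-1-en-2-yl)cyclohept-2-en-1-yl benzoate
Conditions: second-generation Grubbs catalyst (H2IMes)(PCy3)Cl2Ru=CHPh (5 mol %), CH2Cl2 (0.005 M), 40 °C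
Reagents that add atoms: none
Why: Ring-closing metathesis between the vinyl ketone and the vinyl group next to the benzoate should close the seven-membered enone (C1=C5), the 1,1-disubstituted isopropenyl group being too hindered to compete.

Step 6
Reactants: 8 (1R,7S)-4-oxo-7-(prop-1-en-2-yl)cyclohept-2-en-1-yl benzoate
Product: 9 (1R,7S)-7-(3-hydroxyprop-1-en-2-yl)-4-oxocyclohept-2-en-1-yl benzoate
Conditions: SeO2 (0.3 equiv), tBuOOH, CH2Cl2, rt
Reagents that add atoms: tert-butyl hydroperoxide, CC(C)(C)OO
Why: Selenium dioxide allylic oxidation (ene reaction then [2,3]-sigmatropic shift) should select the methyl group of the 1,1-disubstituted alkene and give the C12 alcohol.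

Step 7
Reactants: 9 (1R,7S)-7-(3-hydroxyprop-1-en-2-yl)-4-oxocyclohept-2-en-1-yl benzoate
Product: 10 (1R,7S)-7-[3-(tert-butyldimethylsilyloxy)prop-1-en-2-yl]-4-oxocyclohept-2-en-1-yl benzoate
Conditions: TBSCl, imidazole, CH2Cl2, 0 °C
Reagents that add atoms: tert-butyldimethylsilyl chloride, CC(C)(C)[Si](C)(C)Cl
Why: Silylation of the primary allylic alcohol masks the future lactone carbon as a group that is neither acidic nor a Michael acceptor.

Step 8
Reactants: 10 (1R,7S)-7-[3-(tert-butyldimethylsilyloxy)prop-1-en-2-yl]-4-oxocyclohept-2-en-1-yl benzoate; 11 tert-butyl 4-chloro-3-oxobutanoate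
Product: 13 tert-butyl 6α-benzoyloxy-12-(tert-butyldimethylsilyloxy)-3,10-dioxo-14,15-dinorguai-11(13)-ene-4-carboxylate (cis-fused; 1αH,5αH,7αH; C4 epimers), via Michael adduct 12 (not isolated)
Conditions: K2CO3, NaI (10 mol %), MeCN, 0 °C to rt, slow addition of 11
Reagents that add atoms: none
Why: The potassium enolate of 11 (carbanion at C4) adds to C5 of the enone in a Michael reaction, and the C10 enolate of 12 formed in that addition then displaces the halide at C2, so that C4–C5 and C2–C1 are made in one flask. The closest known reaction type is the domino Michael addition/α-alkylation (Michael-initiated ring closure) of γ-halo-β-keto esters with enals and enones, which gives cyclopentanones. The Michael step is intermolecular and the cyclopentanone closes by 5-exo-tet C-alkylation of the enolate. C5 is set by addition anti to the allylic 6α-benzoate (β face); C1 follows because the three-atom tether on C5 reaches the neighbouring enolate carbon only from the same face (cis fusion, 1α-H and 5α-H); C4 stays enolisable and becomes sp2 in step 11. The step needs chemoselectivity for the ketone-activated C1=C5 bond, secured because the future α-methylene lactone is still a silyl-protected allylic alcohol, and C- over O-alkylation, secured by the five- versus seven-membered transition state; slow addition of 11 limits its self-condensation.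

Step 9
Reactants: 13 the bicyclic diketo ester of step 8
Product: 14 tert-butyl 6α-benzoyloxy-12-(tert-butyldimethylsilyloxy)-3-oxo-15-norguaia-10(14),11(13)-diene-4-carboxylate (1αH,5αH,7αH)
Conditions: Ph3PCH3Br, KOtBu, THF, 0 °C
Reagents that add atoms: methyltriphenylphosphonium bromide, C[P+](c1ccccc1)(c1ccccc1)c1ccccc1.[Br-]
Why: Wittig methylenation should take place only at the C10 ketone because the first equivalent of ylide converts the β-keto ester into its unreactive enolate; low temperature and short time guard C1 against epimerisation.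

Step 10
Reactants: 14 the methylenated keto ester of step 9
Product: 16 tert-butyl 6α,12-dihydroxy-3-oxo-15-norguaia-10(14),11(13)-diene-4-carboxylate (1αH,5αH,7αH), via 6-alcohol 15 (not isolated)
Conditions: K2CO3, MeOH, rt; then 1 M HCl (aq), THF, rt
Reagents that add atoms: none
Why: Transesterification removes the benzoate and dilute acid then cleaves the primary allylic silyl ether, while the tert-butyl β-keto ester should survive both.

Step 11
Reactants: 16 the diol keto ester of step 10
Product: 18 6α,12-dihydroxyguaia-4(15),10(14),11(13)-trien-3-one (1αH,5αH,7αH), via keto acid 17 (not isolated)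
Conditions: ZnBr2, CH2Cl2, rt; then 37% aq CH2O, Et2NH, THF, rt
Reagents that add atoms: formaldehyde, C=O
Why: Lewis-acid cleavage of the tert-butyl ester followed by decarboxylative Mannich methylenation of the β-keto acid should install C15 only at the carbon that carried the carboxyl group (C4).

Step 12
Reactants: 18 6α,12-dihydroxyguaia-4(15),10(14),11(13)-trien-3-one
Product: 19 dehydrozaluzanin C (3-oxoguaia-4(15),10(14),11(13)-trien-12,6α-olide; 1αH,5αH,6βH,7αH)
Conditions: MnO2 (excess), CH2Cl2, rt
Reagents that add atoms: none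
Why: Oxidative lactonisation: MnO2 oxidises the allylic primary alcohol to the enal, the 6-hydroxyl closes to the lactol, and this allylic hemiacetal is oxidised on to the trans-fused α-methylene lactone with retention at C6.

Step 13
Reactants: 10 (1R,7S)-7-[3-(tert-butyldimethylsilyloxy)prop-1-en-2-yl]-4-oxocyclohept-2-en-1-yl benzoate
Product: 20 (4R,5S)-5-[3-(tert-butyldimethylsilyloxy)prop-1-en-2-yl]-4-hydroxycyclohept-2-en-1-one
Conditions: K2CO3 (0.2 equiv), MeOH, 0 °C
Reagents that add atoms: none
Why: Mild transesterification should free O-6 while the silyl ether stays.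

Step 14
Reactants: 20 (4R,5S)-5-[3-(tert-butyldimethylsilyloxy)prop-1-en-2-yl]-4-hydroxycyclohept-2-en-1-one; 11 tert-butyl 4-chloro-3-oxobutanoate
Product: 21 (1R,7S)-7-[3-(tert-butyldimethylsilyloxy)prop-1-en-2-yl]-4-oxocyclohept-2-en-1-yl 4-chloro-3-oxobutanoate
Conditions: toluene, 110 °C, tBuOH distilled off
Reagents that add atoms: none
Why: Thermal transacetoacetylation: 11 loses tert-butanol to an acylketene that acylates the C6 hydroxyl under neutral conditions, so the three-carbon unit is now tethered to O-6.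

Step 15
Reactants: 21 the chloroacetoacetate ester of step 14
Product: 23 6α-hydroxy-12-(tert-butyldimethylsilyloxy)-3,10-dioxo-14,15-dinorguai-11(13)-ene-4-carboxylic acid 4,6-lactone (1βH,5βH,6βH,7αH; C4 enolisable), via lactone Michael adduct 22 (not isolated)
Conditions: K2CO3, NaI (10 mol %), MeCN, rt
Reagents that add atoms: none
Why: The same Michael/alkylation annulation run intramolecularly: 5-exo-trig Michael addition through the ester tether must deliver C4 to C5 syn to O-6 (cis-fused γ-lactone), and 5-exo-tet enolate alkylation then closes the cyclopentanone, which sets the 5β-H configuration of the upper unit.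

Step 16
Reactants: 23 the tricyclic keto lactone of step 15
Product: 24 6α-hydroxy-12-(tert-butyldimethylsilyloxy)-3-oxo-15-norguaia-10(14),11(13)-diene-4-carboxylic acid 4,6-lactone (1βH,5βH,6βH,7αH)
Conditions: Ph3PCH3Br, KOtBu, THF, 0 °C
Reagents that add atoms: methyltriphenylphosphonium bromide, C[P+](c1ccccc1)(c1ccccc1)c1ccccc1.[Br-]
Why: Wittig methylenation of the C10 ketone, the acidic β-keto lactone being masked as its enolate; C1 becomes sp2 later, so its configuration is not critical in this series.

Step 17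
Reactants: 24 the methylenated keto lactone of step 16
Product: 26 12-(tert-butyldimethylsilyloxy)-6α-hydroxyguaia-4(15),10(14),11(13)-trien-3-one (1βH,5βH,7αH), via keto acid 25 (not isolated)
Conditions: LiOH, THF/H2O, 0 °C; then AcOH, 37% aq CH2O, Et2NH, rt
Reagents that add atoms: formaldehyde, C=O
Why: Saponification opens the β-keto lactone (freeing O-6), and decarboxylative Mannich methylenation of the resulting β-keto acid should place C15 on C4.

Step 18
Reactants: 26 the silyl ether enone of step 17
Product: 27 6α,12-dihydroxyguaia-4(15),10(14),11(13)-trien-3-one (1βH,5βH,7αH)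
Conditions: HF·pyridine, THF, 0 °C
Reagents that add atoms: none
Why: Buffered fluoride desilylation should free the primary alcohol without touching the exocyclic enone.

Step 19
Reactants: 27 the 5-epi enone diol of step 18
Product: 28 1,5-bis-epi-dehydrozaluzanin C (3-oxoguaia-4(15),10(14),11(13)-trien-12,6α-olide; 1βH,5βH,6βH,7αH)
Conditions: MnO2 (excess), CH2Cl2, rt
Reagents that add atoms: none
Why: Oxidative lactonisation as in step 12; O-6 is retained, so the lactone is trans-fused while H-5 stays cis to H-6.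

Step 20
Reactants: 28 1,5-bis-epi-dehydrozaluzanin C
Product: 29 3-(tert-butyldimethylsilyloxy)guaia-2,4(15),10(14),11(13)-tetraen-12,6α-olide (1βH,5βH,6βH,7αH)
Conditions: TBSOTf, Et3N, CH2Cl2, −78 °C
Reagents that add atoms: tert-butyldimethylsilyl trifluoromethanesulfonate, CC(C)(C)[Si](C)(C)OS(=O)(=O)C(F)(F)F
Why: Soft enolisation can occur only towards C2 and should give the silyl dienol ether needed for dehydrogenation.

Step 21
Reactants: 29 the silyl dienol ether of step 20; 19 dehydrozaluzanin C (3 equiv)
Product: 31 Diels–Alder adduct (the 1'(10')-ene isomer of the target with 2'α-H), via trienone 30 (not isolated)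
Conditions: Pd(OAc)2 (1.1 equiv), MeCN, rt
Reagents that add atoms: none
Why: Saegusa–Ito oxidation (divalent palladium enolate, β-hydride elimination) should give the s-cis trienone C14'=C10'–C1'=C2', which is trapped by the exocyclic enone of 19 in a normal-demand Diels–Alder reaction; ortho regiochemistry joins C2'–C4 and C14'–C15, the dienophile reacts on its convex α face and the diene on the face of H-5' away from its seven-membered ring, and this pairing is the endo transition state that sets spiro C4.

Step 22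
Reactants: 31 the Diels–Alder adduct of step 21
Product: 32 the target
Conditions: Et3N, CH2Cl2, 0 °C to rt, stopped at full conversion
Reagents that add atoms: none
Why: Base-mediated 1,3-prototropic isomerisation of the β,γ- to the α,β-unsaturated ketone: the ammonium ion should return the C2' proton to C10' within the ion pair on the same α face, which is also the face not covered by the endo cyclopentanone of the lower unit, and brief exposure leaves the vinylogously acidic C5' centre alone.

**Compound list**

1 | (+)-limonene 1,2-oxide ((4R); cis/trans mixture) | CC12OC1C[C@@H](CC2)C(C)=C | starting material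
2 | (3R)-6-oxo-3-(prop-1-en-2-yl)heptanal | CC(=O)CC[C@@H](C(C)=C)CC=O | intermediate
3 | (2S,3S)-1,6-dioxo-3-(prop-1-en-2-yl)heptan-2-yl benzoate | CC(=O)CC[C@@H](C(C)=C)[C@H](OC(=O)c1ccccc1)C=O | intermediate
4 | (3R,4S)-7-oxo-4-(prop-1-en-2-yl)oct-1-en-3-yl benzoate | CC(=O)CC[C@@H](C(C)=C)[C@H](OC(=O)c1ccccc1)C=C | intermediate
5 | (3R,4S)-9-(dimethylamino)-7-oxo-4-(prop-1-en-2-yl)non-1-en-3-yl benzoate (Mannich base) | CN(C)CCC(=O)CC[C@@H](C(C)=C)[C@H](OC(=O)c1ccccc1)C=C | intermediate
6 | trimethylammonium iodide of 5 | C[N+](C)(C)CCC(=O)CC[C@@H](C(C)=C)[C@H](OC(=O)c1ccccc1)C=C.[I-] | intermediate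
7 | (3R,4S)-7-oxo-4-(prop-1-en-2-yl)nona-1,8-dien-3-yl benzoate | C=CC(=O)CC[C@@H](C(C)=C)[C@H](OC(=O)c1ccccc1)C=C | intermediate
8 | (1R,7S)-4-oxo-7-(prop-1-en-2-yl)cyclohept-2-en-1-yl benzoate | O=C1CC[C@@H](C(C)=C)[C@H](OC(=O)c2ccccc2)C=C1 | intermediate
9 | (1R,7S)-7-(3-hydroxyprop-1-en-2-yl)-4-oxocyclohept-2-en-1-yl benzoate | O=C1CC[C@@H](C(=C)CO)[C@H](OC(=O)c2ccccc2)C=C1 | intermediate
10 | (1R,7S)-7-[3-(tert-butyldimethylsilyloxy)prop-1-en-2-yl]-4-oxocyclohept-2-en-1-yl benzoate | O=C1CC[C@@H](C(=C)CO[Si](C)(C)C(C)(C)C)[C@H](OC(=O)c2ccccc2)C=C1 | intermediate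
11 | tert-butyl 4-chloro-3-oxobutanoate | CC(C)(C)OC(=O)CC(=O)CCl | starting material
12 | Michael adduct (C4–C5 bond made; C2 still CH2Cl) | CC(C)(C)OC(=O)C(C(=O)CCl)[C@H]1CC(=O)CC[C@@H](C(=C)CO[Si](C)(C)C(C)(C)C)[C@@H]1OC(=O)c1ccccc1 | intermediate
13 | tert-butyl 6α-benzoyloxy-12-(tert-butyldimethylsilyloxy)-3,10-dioxo-14,15-dinorguai-11(13)-ene-4-carboxylate (1αH,5αH,7αH) | CC(C)(C)OC(=O)C1C(=O)C[C@H]2C(=O)CC[C@@H](C(=C)CO[Si](C)(C)C(C)(C)C)[C@H](OC(=O)c3ccccc3)[C@@H]12 | intermediate
14 | tert-butyl 6α-benzoyloxy-12-(tert-butyldimethylsilyloxy)-3-oxo-15-norguaia-10(14),11(13)-diene-4-carboxylate | CC(C)(C)OC(=O)C1C(=O)C[C@H]2C(=C)CC[C@@H](C(=C)CO[Si](C)(C)C(C)(C)C)[C@H](OC(=O)c3ccccc3)[C@@H]12 | intermediate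
15 | tert-butyl 6α-hydroxy-12-(tert-butyldimethylsilyloxy)-3-oxo-15-norguaia-10(14),11(13)-diene-4-carboxylate | CC(C)(C)OC(=O)C1C(=O)C[C@H]2C(=C)CC[C@@H](C(=C)CO[Si](C)(C)C(C)(C)C)[C@H](O)[C@@H]12 | intermediate
16 | tert-butyl 6α,12-dihydroxy-3-oxo-15-norguaia-10(14),11(13)-diene-4-carboxylate | CC(C)(C)OC(=O)C1C(=O)C[C@H]2C(=C)CC[C@@H](C(=C)CO)[C@H](O)[C@@H]12 | intermediate
17 | 6α,12-dihydroxy-3-oxo-15-norguaia-10(14),11(13)-diene-4-carboxylic acid | OC(=O)C1C(=O)C[C@H]2C(=C)CC[C@@H](C(=C)CO)[C@H](O)[C@@H]12 | intermediate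
18 | 6α,12-dihydroxyguaia-4(15),10(14),11(13)-trien-3-one (1αH,5αH,7αH) | C=C1C(=O)C[C@H]2C(=C)CC[C@@H](C(=C)CO)[C@H](O)[C@@H]12 | intermediate
19 | dehydrozaluzanin C (1αH,5αH,6βH,7αH) | C=C1C(=O)C[C@H]2C(=C)CC[C@H]3C(=C)C(=O)O[C@@H]3[C@@H]12 | intermediate
20 | (4R,5S)-5-[3-(tert-butyldimethylsilyloxy)prop-1-en-2-yl]-4-hydroxycyclohept-2-en-1-one | O=C1CC[C@@H](C(=C)CO[Si](C)(C)C(C)(C)C)[C@H](O)C=C1 | intermediate
21 | (1R,7S)-7-[3-(tert-butyldimethylsilyloxy)prop-1-en-2-yl]-4-oxocyclohept-2-en-1-yl 4-chloro-3-oxobutanoate | O=C1CC[C@@H](C(=C)CO[Si](C)(C)C(C)(C)C)[C@H](OC(=O)CC(=O)CCl)C=C1 | intermediate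
22 | cis-fused lactone Michael adduct (C4–C5 made syn to O-6; C2 still CH2Cl) | O=C1CC[C@@H](C(=C)CO[Si](C)(C)C(C)(C)C)[C@@H]2OC(=O)C(C(=O)CCl)[C@@H]2C1 | intermediate
23 | 6α-hydroxy-12-(tert-butyldimethylsilyloxy)-3,10-dioxo-14,15-dinorguai-11(13)-ene-4-carboxylic acid 4,6-lactone (1βH,5βH) | O=C1CC[C@@H](C(=C)CO[Si](C)(C)C(C)(C)C)[C@@H]2OC(=O)C3C(=O)C[C@H]1[C@H]23 | intermediate
24 | 6α-hydroxy-12-(tert-butyldimethylsilyloxy)-3-oxo-15-norguaia-10(14),11(13)-diene-4-carboxylic acid 4,6-lactone (1βH,5βH) | C=C1CC[C@@H](C(=C)CO[Si](C)(C)C(C)(C)C)[C@@H]2OC(=O)C3C(=O)C[C@H]1[C@H]23 | intermediate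
25 | 6α-hydroxy-12-(tert-butyldimethylsilyloxy)-3-oxo-15-norguaia-10(14),11(13)-diene-4-carboxylic acid (1βH,5βH) | OC(=O)C1C(=O)C[C@@H]2C(=C)CC[C@@H](C(=C)CO[Si](C)(C)C(C)(C)C)[C@H](O)[C@H]12 | intermediate
26 | 12-(tert-butyldimethylsilyloxy)-6α-hydroxyguaia-4(15),10(14),11(13)-trien-3-one (1βH,5βH,7αH) | C=C1C(=O)C[C@@H]2C(=C)CC[C@@H](C(=C)CO[Si](C)(C)C(C)(C)C)[C@H](O)[C@H]12 | intermediate
27 | 6α,12-dihydroxyguaia-4(15),10(14),11(13)-trien-3-one (1βH,5βH,7αH) | C=C1C(=O)C[C@@H]2C(=C)CC[C@@H](C(=C)CO)[C@H](O)[C@H]12 | intermediate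
28 | 1,5-bis-epi-dehydrozaluzanin C (1βH,5βH,6βH,7αH) | C=C1C(=O)C[C@@H]2C(=C)CC[C@H]3C(=C)C(=O)O[C@@H]3[C@H]12 | intermediate
29 | 3-(tert-butyldimethylsilyloxy)guaia-2,4(15),10(14),11(13)-tetraen-12,6α-olide (1βH,5βH) | C=C1C(O[Si](C)(C)C(C)(C)C)=C[C@@H]2C(=C)CC[C@H]3C(=C)C(=O)O[C@@H]3[C@H]12 | intermediate
30 | 3-oxoguaia-1,4(15),10(14),11(13)-tetraen-12,6α-olide (5βH) | C=C1C(=O)C=C2C(=C)CC[C@H]3C(=C)C(=O)O[C@@H]3[C@H]12 | intermediate
31 | Diels–Alder adduct (1'(10')-ene; 2'α-H; spiro C4 as in the target) | C=C1C(=O)[C@@H]2C3=C(CC[C@H]4C(=C)C(=O)O[C@@H]4[C@H]13)CC[C@]21C(=O)C[C@H]2C(=C)CC[C@H]3C(=C)C(=O)O[C@@H]3[C@H]21 | intermediate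
32 | CNP0221188.1 | C=C1C(=O)C2=C3[C@H](CC[C@H]4C(=C)C(=O)O[C@@H]4[C@H]13)CC[C@]21C(=O)C[C@H]2C(=C)CC[C@H]3C(=C)C(=O)O[C@@H]3[C@H]21 | target

**Step count.** 22 steps in total. Longest linear sequence: 17 steps (steps 1–7, then 13–22); steps 8–12 form the branch to 19.

**Steps most likely to fail**

Step 21. The transient trienone may dimerise with itself, may lose its C5' configuration through its vinylogously acidic proton in the presence of acetate, or may add through the wrong endo/facial pairing. The fallback sets out from 29 and replaces palladium dehydrogenation by selenoxide elimination. Selenenylation of 29 with PhSeCl at −78 °C should give the 2-(phenylselanyl) ketone F1. Oxidation with H2O2 at −30 °C in the presence of 19 gives the selenoxide F2, which eliminates syn towards H-1 and releases 30 under neutral, metal-free conditions. Cycloaddition with 19 then returns the route to 31.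

Step 22. Under base the product can re-enolise, so that C10' and C5' drift towards other epimers, or the proton may simply return to C2'. The fallback sets out from 31 and uses acid-catalysed tautomerisation instead (camphorsulfonic acid, catalytic, CH2Cl2, 0 °C). Enolisation of the C3' ketone towards C2' gives the dienol F3. Its ketonisation by protonation at C10' is governed by the face left open by the endo cyclopentanone of the lower unit, and no carbanion is formed at C5'. The fallback comes back at 32.

Step 8. Facial selectivity at C5 may be low, or self-condensation of 11 may outrun the Michael addition. The fallback sets out from 10 and 11 and separates the two bond formations. 11 is converted with TMSCl and Et3N into tert-butyl 4-chloro-3-(trimethylsilyloxy)but-2-enoate F4 (E/Z mixture). A TiCl4-mediated Mukaiyama–Michael addition of F4 to 10 at −78 °C should give 12, here isolated after aqueous work-up. Ring closure of 12 with K2CO3 and NaI in MeCN comes back at 13.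

**Further compounds**

F1 | step 21 | 2-(phenylselanyl)-1,5-bis-epi-dehydrozaluzanin C (C2 epimers) | C=C1C(=O)C([Se]c2ccccc2)[C@@H]2C(=C)CC[C@H]3C(=C)C(=O)O[C@@H]3[C@H]12
F2 | step 21 | selenoxide of F1 | C=C1C(=O)C([Se](=O)c2ccccc2)[C@@H]2C(=C)CC[C@H]3C(=C)C(=O)O[C@@H]3[C@H]12
F3 | step 22 | 3'-hydroxy-2'(3'),1'(10')-dienol tautomer of 31 | C=C1C(O)=C2C3=C(CC[C@H]4C(=C)C(=O)O[C@@H]4[C@H]13)CC[C@]21C(=O)C[C@H]2C(=C)CC[C@H]3C(=C)C(=O)O[C@@H]3[C@H]21
F4 | step 8 | tert-butyl 4-chloro-3-(trimethylsilyloxy)but-2-enoate (E/Z mixture) | CC(C)(C)OC(=O)C=C(CCl)O[Si](C)(C)C
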